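Adding catalyst looks like a sure way to more X, yet at 8.00 d the cedar flask, with 17 µM of L, holds 32.6 % of X, less than the 49.2 % held by the maple flask with 3.9 µM. Something takes X away again, and the row asked for has to be solved from both ends.

| flask | G | L | remark | time |
|---|---|---|---|---|
| birch | 0.081 M (fed, over 6.0 d) | 0.95 µM | run made earlier; the fed solution adds 0.25 times the starting volume |  |
| maple | 0.081 M (fed, over 6.0 d) | 3.9 µM | run made earlier; the fed solution adds 0.25 times the starting volume |  |
| cedar | 0.081 M (fed, over 6.0 d) | 17 µM | run made earlier; the fed solution adds 0.25 times the starting volume |  |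
| Monday's | 0.081 M (fed, over 6.0 d) | 1.0 µM | the fed solution adds 0.25 times the starting volume | 12 d |
| Tuesday's | 0.081 M (fed, over 6.0 d) | 2.0 µM | the fed solution adds 0.25 times the starting volume | 12 d |
| Friday's | 0.081 M (fed, over 6.0 d) | 4.0 µM | the fed solution adds 0.25 times the starting volume | 12 d |
| Sunday's | 0.081 M (fed, over 6.0 d) | 8.0 µM | the fed solution adds 0.25 times the starting volume | 12 d |
| Thursday's | 0.081 M (fed, over 6.0 d) | 15 µM | the fed solution adds 0.25 times the starting volume | 12 d |

| run | time / d | X / % | G / % |
|---|---|---|---|
| birch | 1.67 | 2.0 | 25.0 |
| birch | 3.00 | 6.4 | 42.7 |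
| birch | 5.00 | 13.6 | 68.6 |
| birch | 6.00 | 17.3 | 80.3 |
| birch | 8.00 | 25.8 | 72.3 |
| maple | 1.67 | 8.3 | 18.1 |
| maple | 3.00 | 17.8 | 27.4 |
| maple | 5.00 | 33.9 | 36.9 |
| maple | 6.00 | 40.9 | 40.1 |
| maple | 8.00 | 49.2 | 19.1 |
| cedar | 1.67 | 12.4 | 6.6 |
| cedar | 3.00 | 19.8 | 6.9 |
| cedar | 5.00 | 30.3 | 7.3 |
| cedar | 6.00 | 35.6 | 7.8 |
| cedar | 8.00 | 32.6 | 0.8 |

(scatter of a reading: 0.3 percentage points)

- amounts are per litre of the starting volume; all of the dose is in the solution fed
- the numbers in the tables scatter with a standard deviation of 0.3 percentage points
- steps thought possible: G + L <-> J; J <-> L + X; X + L <-> E + L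
- percentages count the whole charge, also what has not yet gone in
- "hardly changes" means that all values lie within two and a half points (for a concentration: within two and a half percent of the largest)

- amount of X at the end, in percent of the G charged for Monday's, Tuesday's, Friday's, Sunday's, Thursday's, in this order
- the shape of the row from first to last (rises, then falls / falls all the way / rises all the way / hardly changes / falls, then rises)

The high end comes first. By difference from what has been fed, E in cedar stands at 45.7 %, 56.6 % and 66.6 % at 5.00 d, 6.00 d and 8.00 d; the catalyst is too dilute for its bound form to count. The first way takes the last reading as finished. X then makes up 32.9 % of what has reacted, and this is the end share: X divided by X plus E once the two stand in equilibrium, the thermodynamic control of the flask.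

The second way assumes nothing finished. E gains 2.17 times as fast in the first window as in the second. If the net flow is proportional to X minus a fixed fraction of E, with the catalyst equally free in both windows, those two windows give two equations, and the flow stops at a share of 33.2 %. One number comes from a state and the other from rates, and they agree, so the end share is trusted.

After the feed, Sunday's flask gets 1.41 times cedar's catalyst-days and Thursday's 2.65 times, so this reckoning puts both near 32.9 %.

At the low end, Monday's flask resembles birch. Birch's slope after the feed, scaled to 1.0 µM, gives a straight line to 45.1 %, which counts no bending. To compare at one moment, maple's catalyst-days up to 8.00 d are matched at 12 d by 2.60 µM of L, a setting between Tuesday's and Friday's. This reckoning is rough, since the feed fills a different part of the time, but it puts such a flask near maple's 49.2 %, above the 45.1 % and 32.9 % reckoned for the two ends, so the row should rise, then fall.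

The forecast gives 39 %, 53 %, 41 %, 33 % and 32.3 %, shape rises, then falls, holding that at the top of the row “X reaches equilibrium”.

The flasks give 38.9 %, 51.4 %, 40.2 %, 32.4 % and 32.1 %, shape rises, then falls.

    G + L ⇌ J (K = 30.0 M⁻¹, k = 1000 M⁻¹ s⁻¹)
    J ⇌ L + X (K = 1.90 M, k = 0.0730 s⁻¹)
    X + L ⇌ E + L, rate k3*[L]*[X] forward; the back reaction follows from the equilibrium constant (K = 2.10, k = 1.10 M⁻¹ s⁻¹)

On Thursday's flask the end share, applied to what has left G, gives 32.7 % against 32.1 %. The step from X to E is the reason: without it Thursday's flask would hold 98.3 % of X instead of 32.1 %, and the shape of the row would turn. Monday's flask, left until 120 d, has 0.563 % of G remaining, so the end share gives 32.7 %, and the X standing there is 32.1 %.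

Readings and results are calculated with constants of no real substance, and the scatter is random.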